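## The problem

Target 25 is an indane. Throughout, C1 carries the 4-hydroxyphenyl group, C2 the 3,5-dihydroxyphenyl group and C3 the side chain whose carbinol carbon is C8; ring A is the fused benzene ring C3a–C7a with hydroxyls on C5 and C7. The configuration read from the structure is (1R,2S,3R,8R): the three ring substituents alternate faces (1,2-trans and 2,3-trans), and C8 stands in an anti-aldol relationship to C3 along the chain C3a–C3–C8–aryl.

The stereocentres are not equally demanding. C2 is enolisable whenever C1 is a ketone and then settles trans to C3. The C1 aryl group can be brought in last, on the face away from the C2 aryl group. Only the adjacent pair C3/C8 therefore needs absolute control.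

The C8 carbinol is a 4-hydroxybenzylic alcohol. Acid ionises it, and the cation eliminates or is captured by the neighbouring electron-rich rings, so the phenol protecting groups must come off under neutral conditions. The dioxygenated rings are also strong nucleophiles toward electrophilic halogen and toward benzylic cations, and the free pentaphenol is air-sensitive.

The feature that invites a cycloaddition is ring A itself. Its oxygens on C5 and C7 flank C6, so C4–C7 form an acetoacetate unit, and C3a–C7a are the β- and α-carbons of a cyclopentenone whose carbonyl is C1. A halogen on C7a supplies the oxidation level for aromatisation and marks the carbon that must receive the ketene-acetal end of the diene.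

## Retrosynthesis

**Protecting groups (25 from 24 from 23).** The last two operations remove only protecting groups. The five phenols are carried as benzyl ethers and C8 as a tert-butyldimethylsilyl ether. Methyl ethers would need a Lewis-acidic cleavage that the 4-hydroxybenzylic carbinol cannot survive. Hydrogenolysis of 23 gives 24 while the silyl group still shields C8 from benzylic hydrogenolysis, and buffered fluoride then frees 25. The forward steps must be neutral and must not touch the C8–O bond.

**C1–aryl bond (23 from 21 and 22; 21 from 20 from 19).** Cutting this bond last leaves a C1 ketone in 19, which keeps C2 under thermodynamic control and gives the benzannulation its activating carbonyl. Adding an aryl-metal reagent to the ketone and deoxygenating afterwards would place the aryl group cis to C2, so the aryl group is made the nucleophile instead. Alcohol 21 ionises to a cation stabilised by the C5 and C7 oxygens, and arene 22 attacks para, anti to the C2 aryl group. The forward reaction must ionise C1 without ionising C8 and must outrun attack by the substrate's own rings.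

**Ring A (19 from 13 and 17).** Bonds C3a–C4 and C7–C7a are cut together. The alternative, closing the five-membered ring onto a bought dioxygenated arene, would force C3, C8 and C2 to be set on an indane or indene, where C3 is benzylic and easily lost. On cyclopentenone 13 the same centres are ordinary sp3 carbons, and trans control at C2 is thermodynamic. Diene 17 supplies C4–C7 with both oxygens in place. The forward reaction must be regiospecific and must end with loss of halide and of the ketal alkoxy group. No new stereocentre survives.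

**Bromo-enone (13 from 11 from 10).** Halogenating the enone directly would expose the benzyloxy arenes to electrophilic bromine and the base-sensitive enone to amine. The halogen is therefore placed one stage earlier, on the vinylogous ester 10. Its C2 is the most nucleophilic carbon in the molecule. Hydride reduction of 11 and acid hydrolysis (Stork–Danheiser transposition) then deliver 13 with carbonyl, alkene and halogen in the right positions.

**C3–C8 bond (10 from 9 from 5 and 6).** The anti relationship between C3 and C8 is that of an aldol from a ring-locked E-enolate whose carbonyl carbon becomes C3a. The kinetic α′-enolate of vinylogous ester 5 meets this exactly, and its neighbouring aryl-bearing carbon (the future C2) directs aldehyde 6 to the opposite face. One step thus sets C3 and C8 relative to a single relay centre. A conjugate addition of a C8 unit to a cyclopentenone would give an epimerisable 1,4-dicarbonyl or an uncontrolled C8.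

**Relay centre (5 from 4 from 2 and 3; 2 from 1).** The relay centre is made by rhodium-catalysed asymmetric conjugate arylation of ketal enone 2 with boronic acid 3. The ketal holds the future C1 at the ketone oxidation level and fixes the regiochemistry of the enol ether formed when 4 loses its alkoxy group. Enone 2 is the mono-ketal of the symmetrical dione 1. The forward reaction must give high enantioselectivity at a β-carbon next to a quaternary centre.

**Diene (17 from 15 from 14).** Two silylations of the β-keto ester 14, the second through its dienolate, give 17.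

## Roads not taken

**Alternative 1:** a sulfur ylide [4+1] annulation that inserts C2. The cuts are C1–C2 and C2–C3. A benzylic sulfonium ylide, made from bromide A2 and a chiral sulfide, would add to the quinone methide carbon of ester A1. The ester enolate would then displace the sulfonium group and close the five-membered ring to give A3.

- Merits: ring A is bought as an arene, the annulation is convergent, and three ring stereocentres arise in one step under reagent control. In that respect it is better than the chosen plan, which spreads them over three steps.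
- Weak points: the C1 aryl group arrives with two tert-butyl groups that need a strongly Lewis-acidic dealkylation. C3 carries an ester, so C8 and its aryl group must be built afterwards with only acyclic substrate control. The methyl ethers demand a final cleavage that the C8 carbinol cannot survive.
- Against it the chosen plan sets C8 together with C3 in a closed transition state and ends with neutral deprotections.

**Alternative 2:** a radical–polar 1,2-diarylation of indene A4. The cuts are C2–aryl and C1–aryl; no ring closes. An aryl radical from diazonium salt A5 would add to C2 under photoredox catalysis. The C1 radical would be oxidised to the cation and captured by arene A6 to give A7.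

- Merits: both aryl groups enter in one step, anti to each other. This is shorter than the chosen endgame, which needs a reduction and a separate arylation.
- Weak points: A4 must already hold C3 and C8. Its C3–H is doubly allylic and benzylic, so a hydrogen shift that moves the double bond would erase C3. The face of radical attack at C2 is controlled only by the C3 side chain. The C1 cation faces the same competition from the substrate's electron-rich rings as in the chosen plan, but with three components in the flask.
- Against it the chosen plan never places C3 next to an indene double bond and fixes C2 thermodynamically next to a ketone.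

**Alternative 3:** a ring-closing conjunctive coupling. The cuts are C3–C3a and C8–aryl. Aryllithium A9 would convert alkenyl boronate A8 into its ate complex. Zerovalent palladium with a chiral bisphosphine would insert into the aryl triflate bond and induce the 1,2-shift of the aryl group to C8 as the ring closes, giving boronate A10. Oxidation with retention would reveal the C8 hydroxyl.

- Merits: C3 and C8 are created together, and the oxygen is introduced stereospecifically from boron. This answers the C8 problem more securely than an aldol that relies on simple diastereoselection.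
- Weak points: A8 needs C1 and C2 set in an open chain beforehand. The catalyst must override these centres in an intramolecular variant on a 1,2-disubstituted alkenyl boronate. Direct aryl–aryl coupling of the ate complex with the triflate competes. The methyl ethers again end in an incompatible cleavage.
- Against it the chosen plan offers simple, symmetrical starting materials, a boron-enolate chair for the anti relationship and a late oxidation–reduction correction at C8 if needed.

Key step: step 9

Assumption: compounds 1, 3, 6, 14 and 22 are taken as purchasable, and the sense of induction in step 2 is assigned by analogy with cyclopent-2-enone, for which (S)-BINAP gives (S)-3-arylcyclopentanones.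

## Route

Step 1
Reactants: 1 cyclopent-4-ene-1,3-dione
Product: 2 4,4-dimethoxycyclopent-2-en-1-one
Conditions: HC(OMe)3 (1.2 equiv), TsOH·H2O (2 mol %), MeOH, 0 °C → rt; Et3N quench
Reagents that add atoms: trimethyl orthoformate, COC(OC)OC
Why: Acid-catalysed ketalisation with the orthoformate as water scavenger; the first carbonyl of the ene-dione is the more electrophilic, and once it is masked the remaining enone carbonyl is deactivated, so the reaction should stop at the mono-ketal. Compound 2 cannot lose methanol, because that would give a cyclopentadienone.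

Step 2
Reactants: 2 4,4-dimethoxycyclopent-2-en-1-one; 3 [3,5-bis(benzyloxy)phenyl]boronic acid
Product: 5 (4S)-4-[3,5-bis(benzyloxy)phenyl]-3-methoxycyclopent-2-en-1-one, via ketal ketone 4 (not isolated)
Conditions: [Rh(OH)((S)-BINAP)]2 (1.5 mol %), 3 (2 equiv), dioxane–H2O 10:1, 35 °C; then PPTS (10 mol %), toluene, 60 °C
Reagents that add atoms: none
Why: Hayashi–Miyaura rhodium-catalysed asymmetric 1,4-addition of an arylboronic acid to a cyclic enone of the quinone-monoketal type; with (S)-BINAP the aryl group should arrive on the face that gives (S)-3-arylcyclopentanones, which here is (4S)-4, and this centre (the future C2) serves as the relay for all later stereocontrol. Mild acid then ionises the ketal and removes the doubly activated proton next to the carbonyl to give the push–pull enol ether 5; base is avoided because the benzylic γ-proton of 5 would exchange.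

Step 3
Reactants: 5 (4S)-4-[3,5-bis(benzyloxy)phenyl]-3-methoxycyclopent-2-en-1-one; 6 4-(benzyloxy)benzaldehyde
Product: 9 (4S,5S)-4-[3,5-bis(benzyloxy)phenyl]-5-{(R)-[4-(benzyloxy)phenyl](hydroxy)methyl}-3-methoxycyclopent-2-en-1-one, via lithium enolate 7 (not isolated), via dicyclohexylboron enolate 8 (not isolated)
Conditions: LiN(iPr)2 (1.05 equiv), THF, −78 °C; (c-C6H11)2BCl (1.1 equiv), −78 °C; 6 (1.2 equiv), −78 → −40 °C; then MeOH, pH 7 buffer, H2O2, 0 °C
Reagents that add atoms: none
Why: Kinetic α′-deprotonation of a vinylogous ester (Stork–Danheiser enolate), lithium-to-boron exchange and boron aldol addition; the ring-locked E-enol borinate reacts through a Zimmerman–Traxler chair with the aldehyde aryl group equatorial, which gives the anti relationship, (R) at C8. The aldehyde approaches trans to the neighbouring aryl group, which sets the future C3, so both new centres are controlled by the relay centre from step 2.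

Step 4
Reactants: 9 (4S,5S)-4-[3,5-bis(benzyloxy)phenyl]-5-{(R)-[4-(benzyloxy)phenyl](hydroxy)methyl}-3-methoxycyclopent-2-en-1-one
Product: 10 (4S,5S)-4-[3,5-bis(benzyloxy)phenyl]-5-{(R)-[4-(benzyloxy)phenyl][(tert-butyldimethylsilyl)oxy]methyl}-3-methoxycyclopent-2-en-1-one
Conditions: TBSOTf (1.3 equiv), 2,6-lutidine (2 equiv), CH2Cl2, −78 → −20 °C
Reagents that add atoms: tert-butyldimethylsilyl triflate, CC(C)(C)[Si](C)(C)OS(=O)(=O)C(F)(F)F
Why: Silylation of a hindered secondary benzylic alcohol with the silyl triflate and a hindered pyridine base, at a temperature where retro-aldol cleavage and β-elimination of the aldol are slow.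

Step 5
Reactants: 10 (4S,5S)-4-[3,5-bis(benzyloxy)phenyl]-5-{(R)-[4-(benzyloxy)phenyl][(tert-butyldimethylsilyl)oxy]methyl}-3-methoxycyclopent-2-en-1-one
Product: 11 (4S,5S)-4-[3,5-bis(benzyloxy)phenyl]-5-{(R)-[4-(benzyloxy)phenyl][(tert-butyldimethylsilyl)oxy]methyl}-2-bromo-3-methoxycyclopent-2-en-1-one
Conditions: NBS (1.02 equiv), CH2Cl2, −20 → 0 °C, dark
Reagents that add atoms: N-bromosuccinimide, O=C1CCC(=O)N1Br
Why: Electrophilic bromination at C2 of a 3-alkoxy-enone, the enol-ether β-carbon and the most nucleophilic carbon present; at low temperature in a non-polar solvent NBS should leave the benzyloxy arenes alone. Placing the halogen here avoids any halogenation of the base-sensitive enone 13.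

Step 6
Reactants: 11 (4S,5S)-4-[3,5-bis(benzyloxy)phenyl]-5-{(R)-[4-(benzyloxy)phenyl][(tert-butyldimethylsilyl)oxy]methyl}-2-bromo-3-methoxycyclopent-2-en-1-one
Product: 13 (4R,5S)-5-[3,5-bis(benzyloxy)phenyl]-4-{(R)-[4-(benzyloxy)phenyl][(tert-butyldimethylsilyl)oxy]methyl}-2-bromocyclopent-2-en-1-one, via allylic alcohol 12 (not isolated)
Conditions: iBu2AlH (1.3 equiv), CH2Cl2, −78 °C; then 0.5 M HCl, THF, 0 °C
Reagents that add atoms: water, O
Why: Stork–Danheiser 1,3-carbonyl transposition: 1,2-reduction of the vinylogous ester, then acid hydrolysis of the γ-hydroxy enol ether with loss of methanol, gives the 2-bromo-enone. The aryl-bearing carbon is now α to the ketone and stays trans to its neighbour; the descriptor at C4 changes only because the bromine alters ligand priorities.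

Step 7
Reactants: 14 methyl acetoacetate
Product: 15 methyl 3-[(trimethylsilyl)oxy]but-2-enoate (E/Z mixture)
Conditions: TMSCl, Et3N, hexane, rt
Reagents that add atoms: chlorotrimethylsilane, C[Si](C)(C)Cl
Why: O-Silylation of the enol form of a β-keto ester with a silyl chloride and a tertiary amine.

Step 8
Reactants: 15 methyl 3-[(trimethylsilyl)oxy]but-2-enoate
Product: 17 1-methoxy-1,3-bis[(trimethylsilyl)oxy]buta-1,3-diene, via lithium dienolate 16 (not isolated)
Conditions: LiN(iPr)2, THF, −78 °C; TMSCl, −78 → 0 °C
Reagents that add atoms: chlorotrimethylsilane, C[Si](C)(C)Cl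
Why: γ-Deprotonation of the silyloxy enoate and O-silylation of the ester dienolate give the bis(silyloxy)diene (Chan's diene), which is used freshly distilled.

Step 9
Reactants: 13 (4R,5S)-5-[3,5-bis(benzyloxy)phenyl]-4-{(R)-[4-(benzyloxy)phenyl][(tert-butyldimethylsilyl)oxy]methyl}-2-bromocyclopent-2-en-1-one; 17 1-methoxy-1,3-bis[(trimethylsilyl)oxy]buta-1,3-diene
Product: 19 (2S,3R)-2-[3,5-bis(benzyloxy)phenyl]-3-{(R)-[4-(benzyloxy)phenyl][(tert-butyldimethylsilyl)oxy]methyl}-5,7-dihydroxyindan-1-one, via bromo cycloadduct 18 (not isolated)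
Conditions: 17 (3 equiv), toluene, 0 → 60 °C; DBU (2 equiv), 0 °C → rt; then 1 M HCl–THF, 0 °C
Reagents that add atoms: none
Why: Thermal [4+2] cycloaddition of the electron-rich diene 17 with the α-bromo enone 13, concerted but strongly asynchronous or stepwise by Mukaiyama–Michael addition and collapse of the zwitterion: the unsubstituted nucleophilic CH2 terminus bonds to the enone β-carbon (C3a) and the ketene-acetal carbon to the brominated α-carbon (C7a), giving adduct 18. The closest known reaction type is the regiospecific phenol and resorcinol annulation of Danishefsky-, Brassard- and Chan-type dienes with α-halo enones and haloquinones. Ring A closes in this intermolecular [4+2] mode, with C3a–C4 and C7–C7a formed in the same operation. DBU then removes HBr across C3a–C7a (enolisation toward the acidic C2–H, loss of bromide from the α-bromo enolate, proton loss from C3a), and dilute acid ionises the mixed ketal at C7, expels methanol, cleaves both trimethylsilyl ethers and lets the dienone tautomerise to the resorcinol. No new stereocentre survives, because C3a, C7 and C7a all become sp2, so facial selectivity is irrelevant and only regiochemistry counts; it is fixed by the polarity match, with the halogen marking the carbon that receives the ketene-acetal end, which places the oxygens on C5 and C7. C2 can epimerise under DBU but returns to the trans arrangement dictated by C3, and C3 and C8 are not touched. No Lewis acid is used, so the benzylic silyl ether and the benzyl ethers should survive.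

Step 10
Reactants: 19 (2S,3R)-2-[3,5-bis(benzyloxy)phenyl]-3-{(R)-[4-(benzyloxy)phenyl][(tert-butyldimethylsilyl)oxy]methyl}-5,7-dihydroxyindan-1-one
Product: 20 (2S,3R)-5,7-bis(benzyloxy)-2-[3,5-bis(benzyloxy)phenyl]-3-{(R)-[4-(benzyloxy)phenyl][(tert-butyldimethylsilyl)oxy]methyl}indan-1-one
Conditions: BnBr (2.5 equiv), K2CO3 (3 equiv), DMF, rt → 40 °C
Reagents that add atoms: benzyl bromide, BrCc1ccccc1
Why: Williamson benzylation of both phenols; the chelated C7 hydroxyl needs gentle warming. The phenoxides are far more abundant than the hindered C2 enolate, and any epimerisation at C2 can only lead back to the trans isomer.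

Step 11
Reactants: 20 (2S,3R)-5,7-bis(benzyloxy)-2-[3,5-bis(benzyloxy)phenyl]-3-{(R)-[4-(benzyloxy)phenyl][(tert-butyldimethylsilyl)oxy]methyl}indan-1-one
Product: 21 (2S,3R)-5,7-bis(benzyloxy)-2-[3,5-bis(benzyloxy)phenyl]-3-{(R)-[4-(benzyloxy)phenyl][(tert-butyldimethylsilyl)oxy]methyl}indan-1-ol (C1 epimers, hydroxyl mainly cis to the C2 aryl group)
Conditions: NaBH4, THF–MeOH 4:1, 0 °C; neutral work-up
Reagents that add atoms: none
Why: Borohydride reduction of the aryl ketone, with hydride expected anti to the C2 aryl group; the carbinol configuration is irrelevant because C1 is ionised in the next step.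

Step 12
Reactants: 21 (2S,3R)-5,7-bis(benzyloxy)-2-[3,5-bis(benzyloxy)phenyl]-3-{(R)-[4-(benzyloxy)phenyl][(tert-butyldimethylsilyl)oxy]methyl}indan-1-ol; 22 benzyl phenyl ether
Product: 23 (1R,2S,3R)-5,7-bis(benzyloxy)-1-[4-(benzyloxy)phenyl]-2-[3,5-bis(benzyloxy)phenyl]-3-{(R)-[4-(benzyloxy)phenyl][(tert-butyldimethylsilyl)oxy]methyl}indane
Conditions: 22 (20 equiv), TsOH·H2O (5 mol %), HFIP–CH2Cl2 1:2, −20 → 0 °C
Reagents that add atoms: none
Why: Brønsted acid-catalysed Friedel–Crafts benzylation in a fluorinated alcohol; the C1 alcohol ionises to a 2,4-dialkoxybenzylic cation much more readily than the 4-alkoxybenzylic silyl ether at C8. The large excess of unhindered 22 attacks through its para carbon on the face opposite the C2 aryl group, which sets C1 as (R), trans to C2.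

Step 13
Reactants: 23 (1R,2S,3R)-5,7-bis(benzyloxy)-1-[4-(benzyloxy)phenyl]-2-[3,5-bis(benzyloxy)phenyl]-3-{(R)-[4-(benzyloxy)phenyl][(tert-butyldimethylsilyl)oxy]methyl}indane
Product: 24 (1R,2S,3R)-3-{(R)-[(tert-butyldimethylsilyl)oxy](4-hydroxyphenyl)methyl}-2-(3,5-dihydroxyphenyl)-1-(4-hydroxyphenyl)indane-5,7-diol
Conditions: H2 (1 atm), palladium on carbon (10% Pd/C), EtOAc–THF 1:1, rt
Reagents that add atoms: none
Why: Hydrogenolysis of five aryl benzyl ethers in a non-protic medium; the silyl ether is kept on C8 because a free 4-hydroxybenzylic alcohol would itself be prone to hydrogenolysis.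

Step 14
Reactants: 24 (1R,2S,3R)-3-{(R)-[(tert-butyldimethylsilyl)oxy](4-hydroxyphenyl)methyl}-2-(3,5-dihydroxyphenyl)-1-(4-hydroxyphenyl)indane-5,7-diol
Product: 25 (1R,2S,3R)-2-(3,5-dihydroxyphenyl)-3-[(R)-hydroxy(4-hydroxyphenyl)methyl]-1-(4-hydroxyphenyl)indane-5,7-diol (CNP0214825.1)
Conditions: Bu4NF, AcOH (1:1, 8 equiv), THF, 0 °C → rt, under argon
Reagents that add atoms: none
Why: Fluoride cleavage of the secondary silyl ether, buffered with acetic acid so that the polyphenol meets neither strong base nor strong acid, either of which could ionise the 4-hydroxybenzylic carbinol.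

## Compound list

1 | cyclopent-4-ene-1,3-dione | O=C1CC(=O)C=C1 | starting material
2 | 4,4-dimethoxycyclopent-2-en-1-one | COC1(OC)C=CC(=O)C1 | intermediate
3 | [3,5-bis(benzyloxy)phenyl]boronic acid | OB(O)c1cc(OCc2ccccc2)cc(OCc2ccccc2)c1 | starting material
4 | (4S)-4-[3,5-bis(benzyloxy)phenyl]-3,3-dimethoxycyclopentan-1-one (not isolated) | COC1(OC)CC(=O)C[C@H]1c1cc(OCc2ccccc2)cc(OCc2ccccc2)c1 | intermediate
5 | (4S)-4-[3,5-bis(benzyloxy)phenyl]-3-methoxycyclopent-2-en-1-one | COC1=CC(=O)C[C@H]1c1cc(OCc2ccccc2)cc(OCc2ccccc2)c1 | intermediate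
6 | 4-(benzyloxy)benzaldehyde | O=Cc1ccc(OCc2ccccc2)cc1 | starting material
7 | lithium (3S)-3-[3,5-bis(benzyloxy)phenyl]-4-methoxycyclopenta-1,4-dien-1-olate (not isolated) | COC1=CC(O[Li])=C[C@H]1c1cc(OCc2ccccc2)cc(OCc2ccccc2)c1 | intermediate
8 | dicyclohexyl{[(3S)-3-[3,5-bis(benzyloxy)phenyl]-4-methoxycyclopenta-1,4-dien-1-yl]oxy}borane (not isolated) | COC1=CC(OB(C2CCCCC2)C2CCCCC2)=C[C@H]1c1cc(OCc2ccccc2)cc(OCc2ccccc2)c1 | intermediate
9 | (4S,5S)-4-[3,5-bis(benzyloxy)phenyl]-5-{(R)-[4-(benzyloxy)phenyl](hydroxy)methyl}-3-methoxycyclopent-2-en-1-one | COC1=CC(=O)[C@H]([C@@H](O)c2ccc(OCc3ccccc3)cc2)[C@H]1c1cc(OCc2ccccc2)cc(OCc2ccccc2)c1 | intermediate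
10 | (4S,5S)-4-[3,5-bis(benzyloxy)phenyl]-5-{(R)-[4-(benzyloxy)phenyl][(tert-butyldimethylsilyl)oxy]methyl}-3-methoxycyclopent-2-en-1-one | COC1=CC(=O)[C@H]([C@@H](O[Si](C)(C)C(C)(C)C)c2ccc(OCc3ccccc3)cc2)[C@H]1c1cc(OCc2ccccc2)cc(OCc2ccccc2)c1 | intermediate
11 | (4S,5S)-4-[3,5-bis(benzyloxy)phenyl]-5-{(R)-[4-(benzyloxy)phenyl][(tert-butyldimethylsilyl)oxy]methyl}-2-bromo-3-methoxycyclopent-2-en-1-one | COC1=C(Br)C(=O)[C@H]([C@@H](O[Si](C)(C)C(C)(C)C)c2ccc(OCc3ccccc3)cc2)[C@H]1c1cc(OCc2ccccc2)cc(OCc2ccccc2)c1 | intermediate
12 | 4-[3,5-bis(benzyloxy)phenyl]-5-{(R)-[4-(benzyloxy)phenyl][(tert-butyldimethylsilyl)oxy]methyl}-2-bromo-3-methoxycyclopent-2-en-1-ol, ring substituents as in 11, carbinol epimers (not isolated) | COC1=C(Br)C(O)[C@H]([C@@H](O[Si](C)(C)C(C)(C)C)c2ccc(OCc3ccccc3)cc2)[C@H]1c1cc(OCc2ccccc2)cc(OCc2ccccc2)c1 | intermediate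
13 | (4R,5S)-5-[3,5-bis(benzyloxy)phenyl]-4-{(R)-[4-(benzyloxy)phenyl][(tert-butyldimethylsilyl)oxy]methyl}-2-bromocyclopent-2-en-1-one | O=C1C(Br)=C[C@H]([C@@H](O[Si](C)(C)C(C)(C)C)c2ccc(OCc3ccccc3)cc2)[C@H]1c1cc(OCc2ccccc2)cc(OCc2ccccc2)c1 | intermediate
14 | methyl acetoacetate | COC(=O)CC(C)=O | starting material
15 | methyl 3-[(trimethylsilyl)oxy]but-2-enoate (E/Z mixture) | COC(=O)C=C(C)O[Si](C)(C)C | intermediate
16 | lithium 1-methoxy-3-[(trimethylsilyl)oxy]buta-1,3-dien-1-olate (not isolated) | [Li]OC(OC)=CC(=C)O[Si](C)(C)C | intermediate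
17 | 1-methoxy-1,3-bis[(trimethylsilyl)oxy]buta-1,3-diene | CO/C(O[Si](C)(C)C)=C/C(=C)O[Si](C)(C)C | intermediate
18 | 7a-bromo-7-methoxy-5,7-bis[(trimethylsilyl)oxy]-3a,4,7,7a-tetrahydroindan-1-one with the C2 aryl and C3 side chain of 13, mixture at C3a, C7 and C7a (not isolated) | O=C1[C@H](c2cc(OCc3ccccc3)cc(OCc3ccccc3)c2)[C@@H]([C@@H](O[Si](C)(C)C(C)(C)C)c2ccc(OCc3ccccc3)cc2)C2CC(O[Si](C)(C)C)=CC(OC)(O[Si](C)(C)C)C12Br | intermediate
19 | (2S,3R)-2-[3,5-bis(benzyloxy)phenyl]-3-{(R)-[4-(benzyloxy)phenyl][(tert-butyldimethylsilyl)oxy]methyl}-5,7-dihydroxyindan-1-one | O=C1c2c(O)cc(O)cc2[C@H]([C@@H](O[Si](C)(C)C(C)(C)C)c2ccc(OCc3ccccc3)cc2)[C@H]1c1cc(OCc2ccccc2)cc(OCc2ccccc2)c1 | intermediate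
20 | (2S,3R)-5,7-bis(benzyloxy)-2-[3,5-bis(benzyloxy)phenyl]-3-{(R)-[4-(benzyloxy)phenyl][(tert-butyldimethylsilyl)oxy]methyl}indan-1-one | O=C1c2c(OCc3ccccc3)cc(OCc3ccccc3)cc2[C@H]([C@@H](O[Si](C)(C)C(C)(C)C)c2ccc(OCc3ccccc3)cc2)[C@H]1c1cc(OCc2ccccc2)cc(OCc2ccccc2)c1 | intermediate
21 | (2S,3R)-5,7-bis(benzyloxy)-2-[3,5-bis(benzyloxy)phenyl]-3-{(R)-[4-(benzyloxy)phenyl][(tert-butyldimethylsilyl)oxy]methyl}indan-1-ol, C1 epimers | OC1c2c(OCc3ccccc3)cc(OCc3ccccc3)cc2[C@H]([C@@H](O[Si](C)(C)C(C)(C)C)c2ccc(OCc3ccccc3)cc2)[C@H]1c1cc(OCc2ccccc2)cc(OCc2ccccc2)c1 | intermediate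
22 | benzyl phenyl ether | c1ccc(COc2ccccc2)cc1 | starting material
23 | (1R,2S,3R)-5,7-bis(benzyloxy)-1-[4-(benzyloxy)phenyl]-2-[3,5-bis(benzyloxy)phenyl]-3-{(R)-[4-(benzyloxy)phenyl][(tert-butyldimethylsilyl)oxy]methyl}indane | c1ccccc1COc1ccc([C@@H]2c3c(OCc4ccccc4)cc(OCc4ccccc4)cc3[C@H]([C@@H](O[Si](C)(C)C(C)(C)C)c3ccc(OCc4ccccc4)cc3)[C@H]2c2cc(OCc3ccccc3)cc(OCc3ccccc3)c2)cc1 | intermediate
24 | (1R,2S,3R)-3-{(R)-[(tert-butyldimethylsilyl)oxy](4-hydroxyphenyl)methyl}-2-(3,5-dihydroxyphenyl)-1-(4-hydroxyphenyl)indane-5,7-diol | Oc1ccc([C@@H]2c3c(O)cc(O)cc3[C@H]([C@@H](O[Si](C)(C)C(C)(C)C)c3ccc(O)cc3)[C@H]2c2cc(O)cc(O)c2)cc1 | intermediate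
25 | (1R,2S,3R)-2-(3,5-dihydroxyphenyl)-3-[(R)-hydroxy(4-hydroxyphenyl)methyl]-1-(4-hydroxyphenyl)indane-5,7-diol | Oc1ccc([C@@H]2c3c(O)cc(O)cc3[C@H]([C@@H](O)c3ccc(O)cc3)[C@H]2c2cc(O)cc(O)c2)cc1 | target

## Step count and least certain steps

Total: 14 steps. Longest linear sequence: 12 steps (steps 1–6 and 9–14); the diene branch (steps 7 and 8) joins at step 9.

**Step 9 (key step).** The cycloaddition may stall because the enone β-carbon is shielded by the C3 side chain. The diene may add in Michael fashion without ring closure. Bromine may be lost as positive halogen to an enolate instead of leaving with the C3a proton. Base may trigger vinylogous elimination of the silyloxy group from 13.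

Fallback, from 10 back to 19: the ring is built by carbonyl addition and Claisen acylation, with no halogen and no cycloaddition.
- The dianion of methyl acetoacetate F1 (from 14 with NaH, then n-BuLi) adds 1,2 to the vinylogous ester carbonyl of 10 and gives the tertiary carbinol F2.
- Dilute acid effects the Stork–Danheiser transposition to the 3-substituted cyclopentenone keto ester F3.
- NaOMe in methanol then closes ring A by attack of the dienolate α-carbon (C7a) on the ester, and tautomerisation gives 19.

**Step 3 (aldol).** The anti:syn ratio at C8 may be low. The base may also remove the benzylic γ-proton of 5 instead of the α′-proton, which would erode the enantiomeric purity, and the aldolate may revert on work-up.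

Fallback, from 23 back to 23: C8 is reset late by reagent control. Material carried through as a C8 mixture is desilylated with Bu4NF to the pentabenzyl ether alcohol F4 and oxidised with Dess–Martin periodinane to the aryl ketone F5. Epimerisation next to this ketone can only restore the trans ring. Reduction with the Me-CBS oxazaborolidine (whichever enantiomer leads to the required C8 epimer) and BH3·SMe2 gives (R)-configured F4, and silylation as in step 4 returns 23.

**Step 5 (bromination).** Electrophilic substitution of the 3,5-bis(benzyloxy)phenyl ring may compete with bromination of the enol-ether carbon, or a second bromine may enter.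

Fallback, from 10 back to 13: bromine enters as bromide.
- Reduction of 10 with iBu2AlH gives the allylic alcohol F6, and dilute HCl converts it into the halogen-free enone F7.
- Nucleophilic epoxidation (H2O2, NaOH, MeOH, 0 °C) gives the epoxy ketone F8.
- MgBr2·OEt2 opens the epoxide at the α-carbon to the bromohydrin F9, which loses water on treatment with MsCl and Et3N to give 13.

**Step 12 (Friedel–Crafts arylation).** The C1 cation may be captured by the dialkoxy rings of a second substrate molecule faster than by 22. It may lose the C2 proton reversibly, which would scramble C2 through an indene. Attack may occur ortho on 22, or C8 may ionise with loss of the silyl ether.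

Fallback, from 19 to 24: the electrophile is a neutral ortho-quinone methide and the nucleophile is anionic, so neither acid nor competing arenes intervene.
- The non-chelated C5 hydroxyl of 19 is benzylated selectively (BnBr 1.05 equiv, K2CO3, acetone) to the mono-benzyl ether F10.
- NaBH4 gives the 2-hydroxybenzylic alcohol F11.
- Excess 4-(benzyloxy)phenylmagnesium bromide in THF–toluene, with warming, converts the magnesium salt of F11 into the ortho-quinone methide F12.
- The same Grignard reagent adds to C1 of F12 anti to the C2 aryl group and gives the phenol F13.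
- Hydrogenolysis as in step 13 leads to 24.

## Further compounds

F1 | step 9 | dianion of methyl acetoacetate (sodium lithium salt) | [Na+].[Li+].COC(=O)C=C([O-])[CH2-]
F2 | step 9 | methyl 4-[4-[3,5-bis(benzyloxy)phenyl]-5-{(R)-[4-(benzyloxy)phenyl][(tert-butyldimethylsilyl)oxy]methyl}-1-hydroxy-3-methoxycyclopent-2-en-1-yl]-3-oxobutanoate, ring centres as in 10, carbinol epimers | COC1=CC(O)(CC(=O)CC(=O)OC)[C@H]([C@@H](O[Si](C)(C)C(C)(C)C)c2ccc(OCc3ccccc3)cc2)[C@H]1c1cc(OCc2ccccc2)cc(OCc2ccccc2)c1
F3 | step 9 | methyl 4-{(4S,5R)-4-[3,5-bis(benzyloxy)phenyl]-5-[(R)-[4-(benzyloxy)phenyl][(tert-butyldimethylsilyl)oxy]methyl]-3-oxocyclopent-1-en-1-yl}-3-oxobutanoate | O=C1C=C(CC(=O)CC(=O)OC)[C@H]([C@@H](O[Si](C)(C)C(C)(C)C)c2ccc(OCc3ccccc3)cc2)[C@H]1c1cc(OCc2ccccc2)cc(OCc2ccccc2)c1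
F4 | step 3 | (1R,2S,3R)-5,7-bis(benzyloxy)-1-[4-(benzyloxy)phenyl]-2-[3,5-bis(benzyloxy)phenyl]-3-{(R)-[4-(benzyloxy)phenyl](hydroxy)methyl}indane | c1ccccc1COc1ccc([C@@H]2c3c(OCc4ccccc4)cc(OCc4ccccc4)cc3[C@H]([C@@H](O)c3ccc(OCc4ccccc4)cc3)[C@H]2c2cc(OCc3ccccc3)cc(OCc3ccccc3)c2)cc1
F5 | step 3 | [(1R,2S,3R)-5,7-bis(benzyloxy)-3-[4-(benzyloxy)phenyl]-2-[3,5-bis(benzyloxy)phenyl]... C3-aroyl ketone: {(1R,2S,3R)-5,7-bis(benzyloxy)-1-[4-(benzyloxy)phenyl]-2-[3,5-bis(benzyloxy)phenyl]indan-3-yl}[4-(benzyloxy)phenyl]methanone | c1ccccc1COc1ccc([C@@H]2c3c(OCc4ccccc4)cc(OCc4ccccc4)cc3[C@H](C(=O)c3ccc(OCc4ccccc4)cc3)[C@H]2c2cc(OCc3ccccc3)cc(OCc3ccccc3)c2)cc1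
F6 | step 5 | 4-[3,5-bis(benzyloxy)phenyl]-5-{(R)-[4-(benzyloxy)phenyl][(tert-butyldimethylsilyl)oxy]methyl}-3-methoxycyclopent-2-en-1-ol, ring centres as in 10, carbinol epimers | COC1=CC(O)[C@H]([C@@H](O[Si](C)(C)C(C)(C)C)c2ccc(OCc3ccccc3)cc2)[C@H]1c1cc(OCc2ccccc2)cc(OCc2ccccc2)c1
F7 | step 5 | (4S,5S)-5-[3,5-bis(benzyloxy)phenyl]-4-{(R)-[4-(benzyloxy)phenyl][(tert-butyldimethylsilyl)oxy]methyl}cyclopent-2-en-1-one | O=C1C=C[C@H]([C@@H](O[Si](C)(C)C(C)(C)C)c2ccc(OCc3ccccc3)cc2)[C@H]1c1cc(OCc2ccccc2)cc(OCc2ccccc2)c1
F8 | step 5 | 2,3-epoxide of F7 (3-[3,5-bis(benzyloxy)phenyl]-4-{(R)-[4-(benzyloxy)phenyl][(tert-butyldimethylsilyl)oxy]methyl}-6-oxabicyclo[3.1.0]hexan-2-one), epoxide expected anti to the side chain | O=C1C2OC2[C@H]([C@@H](O[Si](C)(C)C(C)(C)C)c2ccc(OCc3ccccc3)cc2)[C@H]1c1cc(OCc2ccccc2)cc(OCc2ccccc2)c1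
F9 | step 5 | 5-[3,5-bis(benzyloxy)phenyl]-4-{(R)-[4-(benzyloxy)phenyl][(tert-butyldimethylsilyl)oxy]methyl}-2-bromo-3-hydroxycyclopentan-1-one, ring centres C4 and C5 as in F7 | O=C1C(Br)C(O)[C@H]([C@@H](O[Si](C)(C)C(C)(C)C)c2ccc(OCc3ccccc3)cc2)[C@H]1c1cc(OCc2ccccc2)cc(OCc2ccccc2)c1
F10 | step 12 | (2S,3R)-5-(benzyloxy)-2-[3,5-bis(benzyloxy)phenyl]-3-{(R)-[4-(benzyloxy)phenyl][(tert-butyldimethylsilyl)oxy]methyl}-7-hydroxyindan-1-one | O=C1c2c(O)cc(OCc3ccccc3)cc2[C@H]([C@@H](O[Si](C)(C)C(C)(C)C)c2ccc(OCc3ccccc3)cc2)[C@H]1c1cc(OCc2ccccc2)cc(OCc2ccccc2)c1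
F11 | step 12 | (2S,3R)-5-(benzyloxy)-2-[3,5-bis(benzyloxy)phenyl]-3-{(R)-[4-(benzyloxy)phenyl][(tert-butyldimethylsilyl)oxy]methyl}indane-1,7-diol, C1 epimers | OC1c2c(O)cc(OCc3ccccc3)cc2[C@H]([C@@H](O[Si](C)(C)C(C)(C)C)c2ccc(OCc3ccccc3)cc2)[C@H]1c1cc(OCc2ccccc2)cc(OCc2ccccc2)c1
F12 | step 12 | ortho-quinone methide from F11: 6-(benzyloxy)-2-[3,5-bis(benzyloxy)phenyl]-1-{(R)-[4-(benzyloxy)phenyl][(tert-butyldimethylsilyl)oxy]methyl}-1,2-dihydroinden-4-one with C3=C3a and C5=C6 unsaturation (inden-4-one numbering), ring centres as in F11 | O=C1C=C(OCc2ccccc2)C=C2[C@H]([C@@H](O[Si](C)(C)C(C)(C)C)c3ccc(OCc4ccccc4)cc3)[C@@H](c3cc(OCc4ccccc4)cc(OCc4ccccc4)c3)C=C12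
F13 | step 12 | (1R,2S,3R)-5-(benzyloxy)-1-[4-(benzyloxy)phenyl]-2-[3,5-bis(benzyloxy)phenyl]-3-{(R)-[4-(benzyloxy)phenyl][(tert-butyldimethylsilyl)oxy]methyl}indan-7-ol | c1ccccc1COc1ccc([C@@H]2c3c(O)cc(OCc4ccccc4)cc3[C@H]([C@@H](O[Si](C)(C)C(C)(C)C)c3ccc(OCc4ccccc4)cc3)[C@H]2c2cc(OCc3ccccc3)cc(OCc3ccccc3)c2)cc1
A1 | alternative 1 | methyl 2-{2-[(3,5-di-tert-butyl-4-oxocyclohexa-2,5-dien-1-ylidene)methyl]-3,5-dimethoxyphenyl}acetate | COC(=O)Cc1cc(OC)cc(OC)c1C=C1C=C(C(C)(C)C)C(=O)C(C(C)(C)C)=C1
A2 | alternative 1 | 3,5-dimethoxybenzyl bromide | COc1cc(CBr)cc(OC)c1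
A3 | alternative 1 | methyl all-trans 1-(3,5-di-tert-butyl-4-hydroxyphenyl)-2-(3,5-dimethoxyphenyl)-5,7-dimethoxyindane-3-carboxylate | CC(C)(C)c1cc(cc(C(C)(C)C)c1O)[C@@H]1c2c(OC)cc(OC)cc2[C@H](C(=O)OC)[C@H]1c1cc(OC)cc(OC)c1
A4 | alternative 2 | 3-[(tert-butyldimethylsilyloxy)(4-methoxyphenyl)methyl]-5,7-dimethoxyindene with the C1=C2 double bond (target numbering), C3 and C8 configured as in the target | COc1ccc([C@H](O[Si](C)(C)C(C)(C)C)[C@@H]2C=Cc3c(OC)cc(OC)cc32)cc1
A5 | alternative 2 | 3,5-dimethoxybenzenediazonium tetrafluoroborate | COc1cc(cc(OC)c1)[N+]#N.F[B-](F)(F)F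
A6 | alternative 2 | anisole | COc1ccccc1
A7 | alternative 2 | C8 tert-butyldimethylsilyl ether of the target pentamethyl ether | COc1ccc([C@@H]2c3c(OC)cc(OC)cc3[C@H]([C@@H](O[Si](C)(C)C(C)(C)C)c3ccc(OC)cc3)[C@H]2c2cc(OC)cc(OC)c2)cc1
A8 | alternative 3 | 2-[(E)-3-(3,5-dimethoxyphenyl)-4-(4-methoxyphenyl)-1-(pinacolatoboryl)but-1-en-4-yl]-3,5-dimethoxyphenyl triflate, C1 and C2 configured as in the target | COc1ccc([C@H](c2c(OC)cc(OC)cc2OS(=O)(=O)C(F)(F)F)[C@@H](/C=C/B2OC(C)(C)C(C)(C)O2)c2cc(OC)cc(OC)c2)cc1
A9 | alternative 3 | 4-methoxyphenyllithium | [Li]c1ccc(OC)cc1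
A10 | alternative 3 | C8 pinacol boronate of the indane pentamethyl ether | COc1ccc([C@@H]2c3c(OC)cc(OC)cc3[C@H]([C@@H](B3OC(C)(C)C(C)(C)O3)c3ccc(OC)cc3)[C@H]2c2cc(OC)cc(OC)c2)cc1
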